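**Plan**

- Numbering: the hydrocarbon core is tetracyclo[6.4.0.0^{2,7}.0^{3,6}]dodecane, with cyclohexane C1/C8–C12, ring A C1–C2–C7–C8, ring B C2–C3–C6–C7, ring C C3–C4–C5–C6 and the octyl chain (C1'–C8') on C10.
- Enabling feature: C4 and C5 of the terminal ring C are bare CH2 groups, so ring C can come from a cyclopentanone fused at C3–C6 by a one-carbon Wolff contraction (cut C5–C6), the expelled carbon leaving later as CO2.
- Further cuts: C2–C3 and C6–C7 of ring B (cyclopentenone plus the C2=C7 cyclobutene, [2+2]); ring A back to a cyclopropane carbaldehyde (carbene ring expansion); C1'–C2' of the chain (copper-catalysed Grignard coupling); the glycerol O–C8' bond (Williamson).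
- Forward order: cyclohexene, then lactone-tethered cyclopropane, then chain joined, then ring A, then ring B with the five-membered ring, then ring C, then decarboxylation and deprotection.
- Stereochemistry: C10 comes from (S)-cyclohex-3-ene-1-carboxylic acid; the ester tether delivers the carbenoid syn to it (C1, C8); exo-face photocycloaddition sets C2, C3, C6 and C7 cis,anti,cis; the Wolff shift retains C6.

Key step: step 13

Remark: the photocycloaddition of step 11 should give both orientations of the cyclopentanone (carbonyl next to C6 or next to C3). The pair is carried on together and converges when the ester carbon is lost in step 15. The compounds of steps 11 to 14 are drawn and numbered as the C6-carbonyl isomer.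

**Route**

Step 1
Reactants: 1 (S)-cyclohex-3-ene-1-carboxylic acid
Product: 2 (S)-cyclohex-3-en-1-ylmethanol
Conditions: LiAlH4 (1.5 equiv), THF, 0 → 25 °C; Na2SO4·10H2O quench
Reagents that add atoms: none
Why: Hydride reduction of the acid runs through the carboxylate, which cannot enolise, so the stereocentre is untouched and the isolated alkene is inert.

Step 2
Reactants: 2 (S)-cyclohex-3-en-1-ylmethanol
Product: 4 (S)-cyclohex-3-en-1-ylmethyl diazoacetate, via (S)-cyclohex-3-en-1-ylmethyl glyoxylate tosylhydrazone 3 (not isolated)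
Conditions: TsNHN=CHCOCl (1.9 equiv), PhNMe2, CH2Cl2, 0 °C; then Et3N (5 equiv), 0 → 25 °C
Reagents that add atoms: glyoxylic acid chloride p-toluenesulfonylhydrazone, Cc1ccc(cc1)S(=O)(=O)N/N=C/C(Cl)=O
Why: Acylation of the primary alcohol followed by base-induced loss of p-toluenesulfinate from the hydrazone (a Bamford–Stevens-type fragmentation) is a standard one-flask synthesis of alkyl diazoacetates and involves no stereocentre.

Step 3
Reactants: 4 (S)-cyclohex-3-en-1-ylmethyl diazoacetate
Product: 5 tricyclic lactone 4-oxatricyclo[4.3.1.0^{2,9}]decan-3-one (cyclopropane and lactone bridge on the same face of the cyclohexane)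
Conditions: Cu(MeCN)4PF6 (5 mol %), CH2Cl2, reflux, syringe-pump addition of 4 over 10 h, final 0.005 M
Reagents that add atoms: none
Why: Intramolecular carbenoid cyclopropanation of an alkenyl diazoacetate, in which the three-atom ester tether can reach only the alkene face syn to the CH2O group and only with the carbonyl endo, so both ring-fusion carbons and the cyclopropane apex are set cis to the side-chain carbon, while slow addition limits dimerisation and a copper carbenoid is reluctant to insert into C–H bonds.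

Step 4
Reactants: 5 tricyclic lactone
Product: 6 methyl 3-(hydroxymethyl)bicyclo[4.1.0]heptane-7-carboxylate (CH2OH, cyclopropane and endo ester all on one face)
Conditions: K2CO3 (0.2 equiv), MeOH, 25 °C; AcOH quench
Reagents that add atoms: methanol, CO
Why: Base-catalysed methanolysis (transesterification) of the bridged seven-membered lactone frees the primary alcohol, and the cyclopropane α-proton is too weakly acidic to epimerise under carbonate.

Step 5
Reactants: 6 methyl 3-(hydroxymethyl)bicyclo[4.1.0]heptane-7-carboxylate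
Product: 7 methyl 3-[(tosyloxy)methyl]bicyclo[4.1.0]heptane-7-carboxylate (configuration as in 6)
Conditions: TsCl (1.3 equiv), Et3N (2 equiv), DMAP (0.1 equiv), CH2Cl2, 0 → 25 °C
Reagents that add atoms: p-toluenesulfonyl chloride, Cc1ccc(cc1)S(=O)(=O)Cl
Why: Sulfonylation of the primary alcohol turns it into a leaving group without touching a stereocentre.

Step 6
Reactants: 8 cis-2-phenyl-1,3-dioxan-5-ol; 9 1,7-dibromoheptane
Product: 11 cis-5-[(7-bromoheptyl)oxy]-2-phenyl-1,3-dioxane, via sodium cis-2-phenyl-1,3-dioxan-5-olate 10 (not isolated)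
Conditions: NaH (1.2 equiv), DMF, 0 °C; then 9 (4 equiv), 0 → 40 °C
Reagents that add atoms: none
Why: Williamson etherification of the secondary alkoxide with a primary bromide, in which the excess of dibromide keeps double alkylation low and the cis acetal is inert to base.

Step 7
Reactants: 7 methyl 3-[(tosyloxy)methyl]bicyclo[4.1.0]heptane-7-carboxylate; 11 cis-5-[(7-bromoheptyl)oxy]-2-phenyl-1,3-dioxane
Product: 13 methyl 3-{8-[(cis-2-phenyl-1,3-dioxan-5-yl)oxy]octyl}bicyclo[4.1.0]heptane-7-carboxylate (configuration as in 6), via 7-[(cis-2-phenyl-1,3-dioxan-5-yl)oxy]heptylmagnesium bromide 12 (not isolated)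
Conditions: 11, Mg, THF, 40 °C; add (1.5 equiv) to 7 and Li2CuCl4 (5 mol %), THF, −40 → 0 °C
Reagents that add atoms: none
Why: Copper-catalysed sp3–sp3 cross-coupling of a primary tosylate with a primary alkyl Grignard reagent should outrun Grignard addition to the hindered methyl ester at low temperature, and it forms the C1'–C2' bond away from every stereocentre.

Step 8
Reactants: 13 chain-bearing cyclopropane methyl ester
Product: 14 3-{8-[(cis-2-phenyl-1,3-dioxan-5-yl)oxy]octyl}bicyclo[4.1.0]heptane-7-carbaldehyde (configuration as in 13)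
Conditions: i-Bu2AlH (1.1 equiv), CH2Cl2, −78 °C; MeOH, aq. potassium sodium tartrate (KNaC4H4O6)
Reagents that add atoms: none
Why: Partial reduction of a methyl ester with i-Bu2AlH stops at the aldehyde because the aluminium hemiacetal persists at −78 °C until work-up, and epimerisation at the cyclopropane carbon would be harmless because that centre disappears in step 10.

Step 9
Reactants: 14 cyclopropane carbaldehyde
Product: 15 (E)-p-toluenesulfonylhydrazone of 14
Conditions: TsNHNH2 (1.05 equiv), THF, 25 °C
Reagents that add atoms: p-toluenesulfonohydrazide, Cc1ccc(cc1)S(=O)(=O)NN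
Why: Condensation of an aldehyde with the sulfonylhydrazide needs no acid catalyst, so the benzylidene acetal is spared.

Step 10
Reactants: 15 tosylhydrazone
Product: 18 cis-fused 10-{8-[(cis-2-phenyl-1,3-dioxan-5-yl)oxy]octyl}bicyclo[4.2.0]oct-7-ene in core numbering (ring A with C2=C7 and chain syn to the four-membered ring), via tosylhydrazone sodium salt 16 (not isolated), via cyclopropyldiazomethane 17 (not isolated)
Conditions: NaH (1.1 equiv), THF, 0 → 25 °C; evaporate; diglyme, 140 °C
Reagents that add atoms: none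
Why: Aprotic Bamford–Stevens reaction in which the salt loses sulfinate and then N2, and the cyclopropylcarbene undergoes its characteristic 1,2-shift ring expansion to the cyclobutene with retention at the migrating ring-fusion carbon, so the cis fusion (C1, C8) and its syn relation to the chain are kept.

Step 11
Reactants: 18 chain-bearing cyclobutene; 19 cyclopent-2-en-1-one
Product: 20 photoadduct ketone (five-membered ring C3–C4–C5–C(=O)–C6 cis-fused to ring B and anti to ring A)
Conditions: 19 (6 equiv, in portions), CH2Cl2, hν (λ > 300 nm, Pyrex), −20 °C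
Reagents that add atoms: none
Why: Enone–alkene [2+2] photocycloaddition through the cyclopentenone triplet, a reaction well precedented for strained cyclobutenes, in which the alkene is attacked on its exo face away from the cyclohexane and the five/four fusion can only be cis, which sets C2, C3, C6 and C7 in the cis,anti,cis pattern.

Step 12
Reactants: 20 photoadduct ketone
Product: 23 α-diazoketone (ring C3–C4H2–C5(=N2)–C(=O)–C6), via lithium enolate 21 (not isolated), via 2-trifluoroacetyl ketone 22 (not isolated)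
Conditions: LiN(SiMe3)2 (1.1 equiv), THF, −78 °C; CF3CO2CH2CF3 (1.2 equiv); aq. NH4Cl; crude in MeCN, MsN3 (1.5 equiv), Et3N (1.5 equiv), H2O (1 equiv), 25 °C
Reagents that add atoms: methanesulfonyl azide, CS(=O)(=O)N=[N+]=[N-]
Why: Detrifluoroacetylative (Regitz-type) diazo transfer in which kinetic enolisation toward the CH2 α-carbon, Claisen trifluoroacetylation and N2 transfer with loss of the N-sulfonyl trifluoroacetamide place the diazo group on the only α-carbon that carries two hydrogens.

Step 13
Reactants: 23 α-diazoketone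
Product: 25 acetal-protected ladderane methyl ester (CO2Me exo on C5), via ketene 24 (not isolated)
Conditions: hν (λ > 300 nm, Pyrex), MeOH/THF 4:1, 0 °C; then NaOMe (0.2 equiv), 25 °C
Reagents that add atoms: methanol, CO
Why: Direct excitation of the diazoketone, held s-cis by the five-membered ring, expels N2 with concerted 1,2-shift of the ring-fusion carbon C6 from the carbonyl carbon to the diazo carbon C5, and the resulting ketene 24 is trapped by methanol as the ester enol and then the ester. The closest known reaction type is the photochemical Wolff ring contraction of 2-diazocyclopentanones fused to cyclobutanes, the established way of finishing a ladderane ring. Ring C (C3–C4–C5–C6) therefore closes by one-carbon contraction of the five-membered ring and not by cyclisation, the new C5–C6 bond being the only skeletal bond made. C6 migrates with retention, so the cis fusion of rings B and C (C3, C6) and its anti relation to ring A from step 11 are carried over unchanged. The one new stereocentre, C5, arises on ketonisation of the enol, where protonation on the open convex face gives the endo ester first and NaOMe equilibrates it to the less hindered exo ester, and since C5 becomes CH2 in step 15 either epimer would serve. The step needs rearrangement to win over O–H insertion into methanol and over 1,2-hydride shift from C4, which the locked s-cis geometry (migrating C–C bond anti-periplanar to the departing N2) and the absence of any other substituent on the carbonyl carbon secure.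

Step 14
Reactants: 25 ladderane methyl ester
Product: 26 ladderane C5 carboxylic acid (acetal retained)
Conditions: LiOH·H2O (5 equiv), THF/MeOH/H2O 3:1:1, 40 °C; 0.5 M HCl to pH 5, 0 °C
Reagents that add atoms: lithium hydroxide, [Li+].[OH-]
Why: Saponification of the unhindered exo ester, where any epimerisation at C5 is irrelevant and the acetal tolerates base and the brief, mildly acidic work-up.

Step 15
Reactants: 26 ladderane C5 carboxylic acid
Product: 28 cis-5-{[8-(tetracyclo[6.4.0.0^{2,7}.0^{3,6}]dodecan-10-yl)octyl]oxy}-2-phenyl-1,3-dioxane (ring C unsubstituted), via thiohydroxamate ester 27 (not isolated)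
Conditions: N-hydroxypyridine-2-thione (1.2 equiv), DCC (1.2 equiv), DMAP (0.1 equiv), CH2Cl2, 0 → 20 °C, dark; then t-BuSH (30 equiv), hν (tungsten lamp), 0 °C
Reagents that add atoms: none
Why: Barton reductive decarboxylation in which the thiohydroxamate ester fragments under visible light to CO2 and the C5 cyclobutyl radical, and the large excess of thiol at low temperature should reduce this radical faster than it can open the strained C3–C6 bond, erasing the C5 stereocentre.

Step 16
Reactants: 28 acetal-protected ladderane ether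
Product: 29 2-{[8-(tetracyclo[6.4.0.0^{2,7}.0^{3,6}]dodecan-10-yl)octyl]oxy}propane-1,3-diol (CNP0193334.1)
Conditions: AcOH/THF/H2O 4:2:1, 45 °C
Reagents that add atoms: none
Why: Acid-catalysed hydrolysis of the benzylidene acetal releases the 1,3-diol, and the saturated ladderane and the dialkyl ether are inert to aqueous acetic acid.

**Compound list**

1 | (S)-cyclohex-3-ene-1-carboxylic acid | OC(=O)[C@H]1CCC=CC1 | starting material
2 | (S)-cyclohex-3-en-1-ylmethanol | OC[C@H]1CCC=CC1 | intermediate
3 | (S)-cyclohex-3-en-1-ylmethyl (E)-2-(tosylhydrazono)acetate | Cc1ccc(cc1)S(=O)(=O)N/N=C/C(=O)OC[C@H]1CCC=CC1 | intermediate (not isolated)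
4 | (S)-cyclohex-3-en-1-ylmethyl diazoacetate | [N-]=[N+]=CC(=O)OC[C@H]1CCC=CC1 | intermediate
5 | 4-oxatricyclo[4.3.1.0^{2,9}]decan-3-one, cyclopropane and lactone bridge on one face | O=C1OC[C@H]2CC[C@@H]3[C@H](C2)[C@H]13 | intermediate
6 | methyl 3-(hydroxymethyl)bicyclo[4.1.0]heptane-7-carboxylate, CH2OH, cyclopropane and endo ester on one face | OC[C@H]1CC[C@@H]2[C@H](C1)[C@@H]2C(=O)OC | intermediate
7 | methyl 3-[(tosyloxy)methyl]bicyclo[4.1.0]heptane-7-carboxylate, configuration as in 6 | Cc1ccc(cc1)S(=O)(=O)OC[C@H]1CC[C@@H]2[C@H](C1)[C@@H]2C(=O)OC | intermediate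
8 | cis-2-phenyl-1,3-dioxan-5-ol (cis-1,3-O-benzylideneglycerol) | c1ccccc1[C@@H]1OC[C@@H](CO1)O | starting material
9 | 1,7-dibromoheptane | BrCCCCCCCBr | starting material
10 | sodium cis-2-phenyl-1,3-dioxan-5-olate | c1ccccc1[C@@H]1OC[C@@H](CO1)[O-].[Na+] | intermediate (not isolated)
11 | cis-5-[(7-bromoheptyl)oxy]-2-phenyl-1,3-dioxane | c1ccccc1[C@@H]1OC[C@@H](CO1)OCCCCCCCBr | intermediate
12 | 7-[(cis-2-phenyl-1,3-dioxan-5-yl)oxy]heptylmagnesium bromide | c1ccccc1[C@@H]1OC[C@@H](CO1)OCCCCCCC[Mg]Br | intermediate (not isolated)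
13 | methyl 3-{8-[(cis-2-phenyl-1,3-dioxan-5-yl)oxy]octyl}bicyclo[4.1.0]heptane-7-carboxylate, chain, cyclopropane and endo ester on one face | c1ccccc1[C@@H]1OC[C@@H](CO1)OCCCCCCCC[C@H]1CC[C@@H]2[C@H](C1)[C@@H]2C(=O)OC | intermediate
14 | 3-{8-[(cis-2-phenyl-1,3-dioxan-5-yl)oxy]octyl}bicyclo[4.1.0]heptane-7-carbaldehyde, configuration as in 13 | c1ccccc1[C@@H]1OC[C@@H](CO1)OCCCCCCCC[C@H]1CC[C@@H]2[C@H](C1)[C@@H]2C=O | intermediate
15 | (E)-p-toluenesulfonylhydrazone of 14 | c1ccccc1[C@@H]1OC[C@@H](CO1)OCCCCCCCC[C@H]1CC[C@@H]2[C@H](C1)[C@@H]2/C=N/NS(=O)(=O)c1ccc(C)cc1 | intermediate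
16 | sodium salt of 15 | [Na+].c1ccccc1[C@@H]1OC[C@@H](CO1)OCCCCCCCC[C@H]1CC[C@@H]2[C@H](C1)[C@@H]2/C=N/[N-]S(=O)(=O)c1ccc(C)cc1 | intermediate (not isolated)
17 | 7-(diazomethyl)-3-{8-[(cis-2-phenyl-1,3-dioxan-5-yl)oxy]octyl}bicyclo[4.1.0]heptane, configuration as in 13 | c1ccccc1[C@@H]1OC[C@@H](CO1)OCCCCCCCC[C@H]1CC[C@@H]2[C@H](C1)[C@@H]2C=[N+]=[N-] | intermediate (not isolated)
18 | cis-fused bicyclo[4.2.0]oct-7-ene (ring A, C2=C7) with the 8-[(cis-2-phenyl-1,3-dioxan-5-yl)oxy]octyl chain on C10 syn to the four-membered ring | c1ccccc1[C@@H]1OC[C@@H](CO1)OCCCCCCCC[C@H]1CC[C@@H]2[C@H](C1)C=C2 | intermediate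
19 | cyclopent-2-en-1-one | O=C1C=CCC1 | starting material
20 | photoadduct ketone, ring C3–C4–C5–C(=O)–C6 cis-fused to ring B and anti to ring A | c1ccccc1[C@@H]1OC[C@@H](CO1)OCCCCCCCC[C@H]1CC[C@@H]2[C@H](C1)[C@H]1[C@@H]3C(=O)CC[C@@H]3[C@@H]21 | intermediate
21 | lithium enolate of 20 (enolised toward C5) | [Li+].c1ccccc1[C@@H]1OC[C@@H](CO1)OCCCCCCCC[C@H]1CC[C@@H]2[C@H](C1)[C@H]1[C@@H]3C([O-])=CC[C@@H]3[C@@H]21 | intermediate (not isolated)
22 | 2-trifluoroacetyl derivative of 20 (CF3CO on C5) | c1ccccc1[C@@H]1OC[C@@H](CO1)OCCCCCCCC[C@H]1CC[C@@H]2[C@H](C1)[C@H]1[C@@H]3C(=O)C(C(=O)C(F)(F)F)C[C@@H]3[C@@H]21 | intermediate (not isolated)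
23 | α-diazoketone (diazo on C5, carbonyl carbon on C6) | c1ccccc1[C@@H]1OC[C@@H](CO1)OCCCCCCCC[C@H]1CC[C@@H]2[C@H](C1)[C@H]1[C@@H]3C(=O)C(=[N+]=[N-])C[C@@H]3[C@@H]21 | intermediate
24 | ketene (C=C=O exocyclic on C5 of the new ring C) | c1ccccc1[C@@H]1OC[C@@H](CO1)OCCCCCCCC[C@H]1CC[C@@H]2[C@H](C1)[C@H]1[C@@H]3C(=C=O)C[C@@H]3[C@@H]21 | intermediate (not isolated)
25 | acetal-protected ladderane methyl ester, CO2Me exo on C5 | c1ccccc1[C@@H]1OC[C@@H](CO1)OCCCCCCCC[C@H]1CC[C@@H]2[C@H](C1)[C@H]1[C@@H]3[C@@H](C(=O)OC)C[C@@H]3[C@@H]21 | intermediate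
26 | acetal-protected ladderane C5 carboxylic acid | c1ccccc1[C@@H]1OC[C@@H](CO1)OCCCCCCCC[C@H]1CC[C@@H]2[C@H](C1)[C@H]1[C@@H]3[C@@H](C(=O)O)C[C@@H]3[C@@H]21 | intermediate
27 | 2-thioxopyridin-1(2H)-yl ester of 26 | c1ccccc1[C@@H]1OC[C@@H](CO1)OCCCCCCCC[C@H]1CC[C@@H]2[C@H](C1)[C@H]1[C@@H]3[C@@H](C(=O)On4ccccc4=S)C[C@@H]3[C@@H]21 | intermediate (not isolated)
28 | cis-5-{[8-(tetracyclo[6.4.0.0^{2,7}.0^{3,6}]dodecan-10-yl)octyl]oxy}-2-phenyl-1,3-dioxane, core cis,anti,cis,anti,cis with the chain syn to ring A | c1ccccc1[C@@H]1OC[C@@H](CO1)OCCCCCCCC[C@H]1CC[C@@H]2[C@H](C1)[C@H]1[C@@H]3CC[C@@H]3[C@@H]21 | intermediate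
29 | 2-{[8-(tetracyclo[6.4.0.0^{2,7}.0^{3,6}]dodecan-10-yl)octyl]oxy}propane-1,3-diol, core cis,anti,cis,anti,cis with the chain syn to ring A | OCC(CO)OCCCCCCCC[C@H]1CC[C@@H]2[C@H](C1)[C@H]1[C@@H]3CC[C@@H]3[C@@H]21 | target

**Step count and risks**

Total: 16 steps. Longest linear sequence: 15 steps (from 1 through steps 1–5 and 7–16; step 6 is a one-step branch).

Steps most likely to fail:

1. Step 3. The carbenoid may be lost to dimerisation or to insertion into the tertiary C–H bond beside the tether before it reaches the ring alkene across a seven-membered bridge. The fallback keeps a face-directing tether but lets a ketene add to the alkene, and it sets out from alcohol 2.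
   - O-alkylation of 2 with bromoacetic acid (NaH, THF) should give 2-{[(1S)-cyclohex-3-en-1-yl]methoxy}acetic acid F1.
   - (COCl)2 converts it to the acid chloride F2. Et3N in refluxing toluene at high dilution releases the alkoxyketene F3, which can add only to the syn face and should close to the tricyclic α-alkoxycyclobutanone F4.
   - SmI2 (THF/MeOH, −78 °C) cleaves the C–O bond next to the carbonyl to give the hydroxymethyl cyclobutanone F5, and TsNHNH2 gives its tosylhydrazone F6.
   - A Shapiro reaction (n-BuLi, 3.3 equiv, THF, −78 → 0 °C) through the dilithio vinyllithium alkoxide F7 gives the cyclobutene alcohol F8 after protonation.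
   - Tosylation gives the tosylate F9, and copper-catalysed coupling with Grignard reagent 12 (no ester present) comes back to the route at cyclobutene 18.

2. Step 15. Strain-driven β-scission of the C5 radical, opening the C3–C6 bond, may compete with hydrogen transfer. The fallback removes the ester carbon by a polar oxidative degradation and sets out from ester 25.
   - KN(SiMe3)2 (THF, −78 °C) forms the potassium enolate F14, and 2-(phenylsulfonyl)-3-phenyloxaziridine hydroxylates it on the exo face to the α-hydroxy ester F15.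
   - LiAlH4 reduces this to the 1,2-diol F16, and NaIO4 (THF/H2O) cleaves the diol to the ring C cyclobutanone F17.
   - TsNHNH2 gives the tosylhydrazone F18. Catecholborane followed by NaOAc·3H2O (CHCl3, reflux) reduces it to the methylene group through the diazene, coming back to the route at 28.

3. Step 7. Addition of the Grignard reagent to the methyl ester may outrun a slow substitution at the β-branched carbon. The fallback makes the same C1'–C2' bond by olefination and sets out from hydroxy ester 6.
   - Swern oxidation of 6 ((COCl)2, DMSO, i-Pr2NEt, −78 °C) gives the aldehyde F10.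
   - Bromide 11 and PPh3 (MeCN, reflux) give the phosphonium bromide F11, which NaN(SiMe3)2 (THF, −78 °C) converts to the ylide F12.
   - Wittig reaction with F10 at −78 °C, cold enough to leave the α-stereocentre alone, gives the Z-alkene F13.
   - Hydrogenation with H2 and RhCl(PPh3)3 (benzene/EtOH), which spares the acetal and the cyclopropane, comes back to the route at 13.

Further compounds
F1 | step 3 | 2-{[(1S)-cyclohex-3-en-1-yl]methoxy}acetic acid | OC(=O)COC[C@H]1CCC=CC1
F2 | step 3 | 2-{[(1S)-cyclohex-3-en-1-yl]methoxy}acetyl chloride | ClC(=O)COC[C@H]1CCC=CC1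
F3 | step 3 | {[(1S)-cyclohex-3-en-1-yl]methoxy}ketene | O=C=COC[C@H]1CCC=CC1
F4 | step 3 | tricyclic α-alkoxycyclobutanone (cis-fused cyclobutanone whose α-oxygen is tied through CH2 to the side-chain carbon, all on one face) | O=C1[C@@H]2CC[C@H](CO3)C[C@@H]2[C@@H]13
F5 | step 3 | cis-fused 3-(hydroxymethyl)bicyclo[4.2.0]octan-7-one, CH2OH syn to the four-membered ring | OC[C@H]1CC[C@@H]2[C@H](C1)CC2=O
F6 | step 3 | p-toluenesulfonylhydrazone of F5 | OC[C@H]1CC[C@@H]2[C@H](C1)CC2=NNS(=O)(=O)c1ccc(C)cc1
F7 | step 3 | dilithio vinyllithium alkoxide from F6 | [Li]OC[C@H]1CC[C@@H]2[C@H](C1)C=C2[Li]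
F8 | step 3 | cis-fused bicyclo[4.2.0]oct-7-en-3-ylmethanol, CH2OH syn to the cyclobutene | OC[C@H]1CC[C@@H]2[C@H](C1)C=C2
F9 | step 3 | p-toluenesulfonate of F8 | Cc1ccc(cc1)S(=O)(=O)OC[C@H]1CC[C@@H]2[C@H](C1)C=C2
F10 | step 7 | methyl 3-formylbicyclo[4.1.0]heptane-7-carboxylate, configuration as in 6 | O=C[C@H]1CC[C@@H]2[C@H](C1)[C@@H]2C(=O)OC
F11 | step 7 | {7-[(cis-2-phenyl-1,3-dioxan-5-yl)oxy]heptyl}triphenylphosphonium bromide | [Br-].c1ccccc1[C@@H]1OC[C@@H](CO1)OCCCCCCC[P+](c1ccccc1)(c1ccccc1)c1ccccc1
F12 | step 7 | {7-[(cis-2-phenyl-1,3-dioxan-5-yl)oxy]heptylidene}triphenylphosphorane | c1ccccc1[C@@H]1OC[C@@H](CO1)OCCCCCCC=P(c1ccccc1)(c1ccccc1)c1ccccc1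
F13 | step 7 | (Z)-1',2'-dehydro analogue of 13 | c1ccccc1[C@@H]1OC[C@@H](CO1)OCCCCCC/C=C\[C@H]1CC[C@@H]2[C@H](C1)[C@@H]2C(=O)OC
F14 | step 15 | potassium enolate of ester 25 | [K+].c1ccccc1[C@@H]1OC[C@@H](CO1)OCCCCCCCC[C@H]1CC[C@@H]2[C@H](C1)[C@H]1[C@@H]3C(=C([O-])OC)C[C@@H]3[C@@H]21
F15 | step 15 | C5 α-hydroxy ester (OH exo; configuration at C5 immaterial) | c1ccccc1[C@@H]1OC[C@@H](CO1)OCCCCCCCC[C@H]1CC[C@@H]2[C@H](C1)[C@H]1[C@@H]3[C@](O)(C(=O)OC)C[C@@H]3[C@@H]21
F16 | step 15 | C5 hydroxy, hydroxymethyl diol | c1ccccc1[C@@H]1OC[C@@H](CO1)OCCCCCCCC[C@H]1CC[C@@H]2[C@H](C1)[C@H]1[C@@H]3[C@](O)(CO)C[C@@H]3[C@@H]21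
F17 | step 15 | ring C cyclobutanone (C5 ketone) | c1ccccc1[C@@H]1OC[C@@H](CO1)OCCCCCCCC[C@H]1CC[C@@H]2[C@H](C1)[C@H]1[C@@H]3C(=O)C[C@@H]3[C@@H]21
F18 | step 15 | p-toluenesulfonylhydrazone of F17 | c1ccccc1[C@@H]1OC[C@@H](CO1)OCCCCCCCC[C@H]1CC[C@@H]2[C@H](C1)[C@H]1[C@@H]3C(=NNS(=O)(=O)c4ccc(C)cc4)C[C@@H]3[C@@H]21
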